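The overall equation takes one partner for each starting material, so the excess of partner over starting material, bound forms counted, stays what the charge made it. That excess is 10.0 mM in the south run, 0.0700 M in the east run and 0.230 M in the north run.

common to all: catalyst 0.500 mM
- south: starting material 50.0 mM; partner 60.0 mM
- north-west: starting material 20.0 mM; partner 30.0 mM
- east: starting material 50.0 mM; partner 120 mM
- north: starting material 50.0 mM; partner 280 mM; time 13 min

| south run: time / min | south run: [target] / mM | north-west run: time / min | north-west run: [target] / mM | east run: time / min | east run: [target] / mM |
|---|---|---|---|---|---|
| 0.58 | 2.0 | 0.58 | 0.5 | 0.58 | 4.0 |
| 1.8 | 5.3 | 1.8 | 1.2 | 1.8 | 10.5 |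
| 3.4 | 9.2 | 3.4 | 3.1 | 3.4 | 16.3 |
| 5.3 | 12.9 | 5.3 | 4.3 | 5.3 | 22.1 |
| 7.6 | 17.2 | 7.6 | 6.4 | 7.6 | 27.8 |
| 10 | 20.0 | 10 | 8.4 | 10 | 32.2 |
| 13 | 23.2 | 13 | 9.7 | 13 | 35.4 |

(standard deviation of a reading: 0.4 mM)

* apparent order in [partner] of the starting rate, round the charge of the south run (the rate where two percent of its starting material have turned into target)
* apparent order in [starting material] of the starting rate, round the charge of the south run (the rate where two percent of its starting material have turned into target) (one fixed amount of target, the same in the runs compared)
* the north-west run starts with 30.0 mM less of starting material and of partner than the south run, and with no target. Compared where both hold the same amount of starting material, once fifteen percent of what the north-west run was charged with has turned into target, is the north-west run faster, slower or alike (within a tenth)?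
* target in the north run at 13 min, as a share of the starting material charged

- Overall: starting material + partner -> target, with catalyst as catalyst.
- Constant volume, constant temperature.
- A reading of a species includes what of it is bound.
- An order is taken over about fifteen percent of the charge, up and down.

Work with fractions left: s for the starting material and p for the partner, each as a share of its own charge. One reading of target gives both.

The bench rule is pseudo-first-order. Treat p as steady, let ln s fall evenly with time, and scale its slope with the partner charge. The last reading of the east run gives s = 0.292. Scaled by 2.33, the rule leaves 5.66 % in the north run.

The border lies in the ratio of the charges. The north run holds less starting material than partner, so starting material is the limiting reagent there, and if it were used up, p would end at 0.821. In the east run, which the rule was scaled from, p would end lower, at 0.583, so p is steady in neither run, and less so in the east run.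

The excess mends this. If the rate goes with starting material times partner, ln(p/s) grows evenly with time. Call its growth per minute and per unit of excess the pace. My reckoning takes it from the east run's last reading: 0.969 M⁻¹ min⁻¹. The south run, with the same charge of starting material, reads 1.04 M⁻¹ min⁻¹, close to it.

Since p = (excess + starting charge × s) / partner charge, the east pace leaves 4.58 % in the north run. So I commit to 95.4 % of target.

The forecast gives 0.95 for the order in partner, 0.6 for the order in starting material, faster for the north-west run, and 93 % of target in the north run, lower than mine. Its words: “I shade this down slightly for possible saturation in partner”.

The north run gives 97.8 % at 13 min. The apparent order in starting material is 0.41, below one, with 1.0 in partner and the north-west run faster.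

    catalyst + starting material ⇌ catalyst-substrate complex, settled at all times (33.70 M⁻¹)
    catalyst-substrate complex + partner → target + catalyst + by-product (361.8 M⁻¹ min⁻¹)
    catalyst + target ⇌ catalyst-product complex, settled at all times (43.30 M⁻¹)
    2 starting material ⇌ idle substrate dimer, settled at all times (84.80 M⁻¹)

Read back from the north run, the pace is 1.21 M⁻¹ min⁻¹, above the east value. The north-west run reaches s = 0.5 at 14.7 min, which gives a pace of 1.95 M⁻¹ min⁻¹, twice the east value.

All runs are simulated on assumed constants; scatter was added.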